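**Retrosynthetic overview**
- The target is reached by late C6 acetylation and chemoselective isopropenyl hydrogenation of a ten-membered homoallylic alcohol; the angelate is installed early and serves as the C3 protecting group.
- Key step: instead of closing the ring at the alkene or epoxidising a preformed germacradiene, the ten-membered ring is closed at C6–C7 by an intramolecular palladium-catalysed, Et2Zn-driven umpolung allylation of an epoxy aldehyde by its own terminal allylic chloride. This forms the ring and both the C6 and C7 stereocentres at once.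
- The acyclic precursor is a 4-oxygenated farnesyl chain; one Sharpless kinetic-resolution epoxidation sets C3, C4 and C5 together.
- The C15 chain comes from geranyl chloride (α-selective allylbarium addition) and a C5 enal (Wittig).
- Ring order: oxirane first (step 3), cyclodecene second (step 8).

Assumption: 1, 2, 4 and 8 are bought; "C1–C12" in the Why lines is germacrane numbering (C1=C10 alkene, C3 angelate, C4–C5 epoxide, C6 acetate, C7 isopropyl), while names of acyclic compounds use dodecane numbering.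

**Step 1**
Reactants: 1 (tert-butyldimethylsilyloxy)acetaldehyde; 2 2-(triphenylphosphoranylidene)propanal
Product: 3 (E)-4-(tert-butyldimethylsilyloxy)-2-methylbut-2-enal
Conditions: toluene, 80 °C
Reagents that add atoms: none
Why: Wittig olefination with a formyl-stabilised ylide is E-selective, which fixes the trisubstituted alkene geometry that later becomes the trans C4–C5 epoxide.

**Step 2**
Reactants: 4 geranyl chloride [(2E)-1-chloro-3,7-dimethylocta-2,6-diene]; 3 (E)-4-(tert-butyldimethylsilyloxy)-2-methylbut-2-enal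
Product: 6 rac-(2E,6E)-1-(tert-butyldimethylsilyloxy)-3,7,11-trimethyldodeca-2,6,10-trien-4-ol, via geranylbarium chloride 5 (not isolated)
Conditions: BaI2, Li, biphenyl, THF, rt; 4, −78 °C; then 3, −78 °C; aq NH4Cl
Reagents that add atoms: none
Why: Grignard-type carbonyl allylation with an allylbarium reagent, which unlike magnesium, zinc or chromium allyls reacts at its α-carbon with retention of the E geometry and adds 1,2 to the enal, giving the linear 4-hydroxyfarnesyl chain; the new carbinol centre (later C3) is racemic and is resolved in step 3.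

**Step 3**
Reactants: 6 rac-(2E,6E)-1-(tert-butyldimethylsilyloxy)-3,7,11-trimethyldodeca-2,6,10-trien-4-ol
Product: 7 (2R,3R,4R,6E)-1-(tert-butyldimethylsilyloxy)-2,3-epoxy-3,7,11-trimethyldodeca-6,10-dien-4-ol
Conditions: Ti(OiPr)4 (10 mol %), D-(−)-diisopropyl tartrate (15 mol %), t-BuOOH (0.55 equiv), 4 Å MS, CH2Cl2, −20 °C
Reagents that add atoms: tert-butyl hydroperoxide, CC(C)(C)OO
Why: Sharpless asymmetric epoxidation run as a kinetic resolution, in which the (2S,3S)-tartrate catalyst epoxidises the (R)-alcohol much faster than the (S)-alcohol, on the alkene face opposite to the one L-(+)-tartrate uses with geraniol, and gives the erythro (anti) epoxy alcohol, so the centres that become C3, C4 and C5 (all R) are set together, while unreacted (S)-6 and the minor threo isomer are removed by chromatography (yield capped at 50 %).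

**Step 4**
Reactants: 7 (2R,3R,4R,6E)-1-(tert-butyldimethylsilyloxy)-2,3-epoxy-3,7,11-trimethyldodeca-6,10-dien-4-ol; 8 angelic acid [(Z)-2-methylbut-2-enoic acid]
Product: 10 (2R,3R,4R,6E)-1-(tert-butyldimethylsilyloxy)-2,3-epoxy-3,7,11-trimethyldodeca-6,10-dien-4-yl (Z)-2-methylbut-2-enoate, via angelic 2,4,6-trichlorobenzoic anhydride 9 (not isolated)
Conditions: 8, 2,4,6-trichlorobenzoyl chloride, Et3N, toluene, rt; then 7, 80 °C
Reagents that add atoms: none
Why: Yamaguchi-type mixed-anhydride esterification run without a nucleophilic catalyst, the variant that transfers the angeloyl group without Z-to-E isomerisation to the tiglate; acylation is on oxygen, so C3 keeps its configuration, and the ester also blocks Payne rearrangement in later steps.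

**Step 5**
Reactants: 10 (2R,3R,4R,6E)-1-(tert-butyldimethylsilyloxy)-2,3-epoxy-3,7,11-trimethyldodeca-6,10-dien-4-yl (Z)-2-methylbut-2-enoate
Product: 11 (2R,3R,4R,6E)-1-(tert-butyldimethylsilyloxy)-10-chloro-2,3-epoxy-3,7,11-trimethyldodeca-6,11-dien-4-yl (Z)-2-methylbut-2-enoate (both C10 epimers)
Conditions: PhSeCl (10 mol %), N-chlorosuccinimide (1.1 equiv), CH2Cl2, rt
Reagents that add atoms: N-chlorosuccinimide, O=C1CCC(=O)N1Cl
Why: Selenium-catalysed ene-type allylic chlorination, in which the electrophilic PhSeCl/NCS system should prefer the most electron-rich and least hindered alkene, the terminal Me2C=CH (the internal alkene is shielded and inductively deactivated by the neighbouring C3 ester, the angelate alkene is electron-poor), and gives the transposed secondary allylic chloride, whose new C–Cl centre (dodecane C10, about 1:1) is erased on ionisation in step 8.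

**Step 6**
Reactants: 11 (2R,3R,4R,6E)-1-(tert-butyldimethylsilyloxy)-10-chloro-2,3-epoxy-3,7,11-trimethyldodeca-6,11-dien-4-yl (Z)-2-methylbut-2-enoate
Product: 12 (2R,3R,4R,6E)-10-chloro-2,3-epoxy-1-hydroxy-3,7,11-trimethyldodeca-6,11-dien-4-yl (Z)-2-methylbut-2-enoate (both C10 epimers)
Conditions: HF·pyridine, pyridine, THF, 0 °C to rt
Reagents that add atoms: none
Why: Fluoride-mediated desilylation with pyridine-buffered HF·pyridine cleaves the primary silyl ether while the epoxide, the angelate and the allylic chloride are inert to these weakly acidic, weakly nucleophilic conditions.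

**Step 7**
Reactants: 12 (2R,3R,4R,6E)-10-chloro-2,3-epoxy-1-hydroxy-3,7,11-trimethyldodeca-6,11-dien-4-yl (Z)-2-methylbut-2-enoate
Product: 13 (2S,3R,4R,6E)-10-chloro-2,3-epoxy-3,7,11-trimethyl-1-oxododeca-6,11-dien-4-yl (Z)-2-methylbut-2-enoate (both C10 epimers; the C2 label becomes S only because the formyl group now outranks C3)
Conditions: TEMPO (10 mol %), PhI(OAc)2 (1.2 equiv), CH2Cl2, rt
Reagents that add atoms: none
Why: Oxoammonium (TEMPO/PhI(OAc)2) oxidation stops at the aldehyde and is mild enough for the α,β-epoxy aldehyde (no epimerisation at C5), the allylic chloride and the alkenes.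

**Step 8**
Reactants: 13 (2S,3R,4R,6E)-10-chloro-2,3-epoxy-3,7,11-trimethyl-1-oxododeca-6,11-dien-4-yl (Z)-2-methylbut-2-enoate
Product: 16 (1(10)E,3R,4R,5R,6S,7R)-4,5-epoxy-6-hydroxygermacra-1(10),11-dien-3-yl (Z)-2-methylbut-2-enoate, via allylpalladium chloride 14 (not isolated), via allyl(ethyl)zinc 15 (not isolated)
Conditions: Pd(PPh3)4 (10 mol %), Et2Zn (4 equiv), THF, rt, syringe-pump addition of 13 to 0.005 M; aq NH4Cl
Reagents that add atoms: none
Why: Intramolecular Tamaru-type umpolung allylation, in which zerovalent palladium ionises either C–Cl epimer of 13 to the same allylpalladium chloride, Et2Zn transmetalates it to a nucleophilic allylzinc, and this attacks the aldehyde through its substituted terminus (C7) in a chair six-membered transition state where zinc chelation by the epoxide oxygen (C5 axial, attack on the aldehyde face syn to H5) is expected to give the 5,6-threo relationship (6S) and the equatorial C8 of the E-allylzinc to give 7R, the relative configuration also obtained when this ring closure is run on the 3-unsubstituted epoxyfarnesal chloride.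

**Step 9**
Reactants: 16 (1(10)E,3R,4R,5R,6S,7R)-4,5-epoxy-6-hydroxygermacra-1(10),11-dien-3-yl (Z)-2-methylbut-2-enoate
Product: 17 (1(10)E,3R,4R,5R,6S,7R)-4,5-epoxy-6-hydroxygermacr-1(10)-en-3-yl (Z)-2-methylbut-2-enoate
Conditions: H2 (1 atm), RhCl(PPh3)3 (10 mol %), benzene, rt
Reagents that add atoms: none
Why: Homogeneous hydrogenation with RhCl(PPh3)3 reduces the unhindered 1,1-disubstituted isopropenyl alkene far faster than the trisubstituted ring alkene or the conjugated trisubstituted angelate alkene, and no stereocentre is created or touched.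

**Step 10**
Reactants: 17 (1(10)E,3R,4R,5R,6S,7R)-4,5-epoxy-6-hydroxygermacr-1(10)-en-3-yl (Z)-2-methylbut-2-enoate
Product: 18 (1(10)E,3R,4R,5R,6S,7R)-6-acetoxy-4,5-epoxygermacr-1(10)-en-3-yl (Z)-2-methylbut-2-enoate (target)
Conditions: Ac2O, pyridine, DMAP (5 mol %), CH2Cl2, 0 °C to rt
Reagents that add atoms: acetic anhydride, CC(=O)OC(C)=O
Why: DMAP-catalysed O-acetylation (nucleophilic acyl transfer) of the remaining secondary alcohol proceeds with retention at C6, and the angelate and epoxide are stable to these mildly basic conditions.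

**Compound list**
1 | (tert-butyldimethylsilyloxy)acetaldehyde | O=CCO[Si](C)(C)C(C)(C)C | starting material
2 | 2-(triphenylphosphoranylidene)propanal | CC(C=O)=P(c1ccccc1)(c1ccccc1)c1ccccc1 | starting material
3 | (E)-4-(tert-butyldimethylsilyloxy)-2-methylbut-2-enal | O=C/C(C)=C/CO[Si](C)(C)C(C)(C)C | intermediate
4 | geranyl chloride, (2E)-1-chloro-3,7-dimethylocta-2,6-diene | ClC/C=C(\C)CCC=C(C)C | starting material
5 | geranylbarium chloride, (2E)-3,7-dimethylocta-2,6-dien-1-ylbarium chloride | Cl[Ba]C/C=C(\C)CCC=C(C)C | intermediate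
6 | rac-(2E,6E)-1-(tert-butyldimethylsilyloxy)-3,7,11-trimethyldodeca-2,6,10-trien-4-ol (racemic at C4) | CC(C)=CCC/C(C)=C/CC(O)/C(C)=C/CO[Si](C)(C)C(C)(C)C | intermediate
7 | (2R,3R,4R,6E)-1-(tert-butyldimethylsilyloxy)-2,3-epoxy-3,7,11-trimethyldodeca-6,10-dien-4-ol | O[C@@H]([C@@]1(C)O[C@@H]1CO[Si](C)(C)C(C)(C)C)C/C=C(\C)CCC=C(C)C | intermediate
8 | angelic acid, (Z)-2-methylbut-2-enoic acid | C/C=C(/C)C(=O)O | starting material
9 | angelic 2,4,6-trichlorobenzoic anhydride | C/C=C(/C)C(=O)OC(=O)c1c(Cl)cc(Cl)cc1Cl | intermediate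
10 | (2R,3R,4R,6E)-1-(tert-butyldimethylsilyloxy)-2,3-epoxy-3,7,11-trimethyldodeca-6,10-dien-4-yl (Z)-2-methylbut-2-enoate | C/C=C(/C)C(=O)O[C@@H]([C@@]1(C)O[C@@H]1CO[Si](C)(C)C(C)(C)C)C/C=C(\C)CCC=C(C)C | intermediate
11 | (2R,3R,4R,6E)-1-(tert-butyldimethylsilyloxy)-10-chloro-2,3-epoxy-3,7,11-trimethyldodeca-6,11-dien-4-yl (Z)-2-methylbut-2-enoate, both C10 epimers | C/C=C(/C)C(=O)O[C@@H]([C@@]1(C)O[C@@H]1CO[Si](C)(C)C(C)(C)C)C/C=C(\C)CCC(Cl)C(C)=C | intermediate
12 | (2R,3R,4R,6E)-10-chloro-2,3-epoxy-1-hydroxy-3,7,11-trimethyldodeca-6,11-dien-4-yl (Z)-2-methylbut-2-enoate, both C10 epimers | C/C=C(/C)C(=O)O[C@@H]([C@@]1(C)O[C@@H]1CO)C/C=C(\C)CCC(Cl)C(C)=C | intermediate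
13 | (2S,3R,4R,6E)-10-chloro-2,3-epoxy-3,7,11-trimethyl-1-oxododeca-6,11-dien-4-yl (Z)-2-methylbut-2-enoate, both C10 epimers | C/C=C(/C)C(=O)O[C@@H]([C@@]1(C)O[C@@H]1C=O)C/C=C(\C)CCC(Cl)C(C)=C | intermediate
14 | η3-allylpalladium chloride from 13 (phosphine ligands omitted, drawn as the primary E σ-allyl form) | C/C=C(/C)C(=O)O[C@@H]([C@@]1(C)O[C@@H]1C=O)C/C=C(\C)CC/C=C(\C)C[Pd]Cl | intermediate
15 | allyl(ethyl)zinc from 14 (drawn as the primary E σ-allyl form) | C/C=C(/C)C(=O)O[C@@H]([C@@]1(C)O[C@@H]1C=O)C/C=C(\C)CC/C=C(\C)C[Zn]CC | intermediate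
16 | (1(10)E,3R,4R,5R,6S,7R)-4,5-epoxy-6-hydroxygermacra-1(10),11-dien-3-yl (Z)-2-methylbut-2-enoate (ten-membered ring, 7-isopropenyl) | C/C=C(/C)C(=O)O[C@@H]1C/C=C(\C)CC[C@H](C(C)=C)[C@H](O)[C@H]2O[C@@]21C | intermediate
17 | (1(10)E,3R,4R,5R,6S,7R)-4,5-epoxy-6-hydroxygermacr-1(10)-en-3-yl (Z)-2-methylbut-2-enoate (7-isopropyl) | C/C=C(/C)C(=O)O[C@@H]1C/C=C(\C)CC[C@H](C(C)C)[C@H](O)[C@H]2O[C@@]21C | intermediate
18 | (1(10)E,3R,4R,5R,6S,7R)-6-acetoxy-4,5-epoxygermacr-1(10)-en-3-yl (Z)-2-methylbut-2-enoate | C/C=C(/C)C(=O)O[C@@H]1C/C=C(\C)CC[C@H](C(C)C)[C@H](OC(C)=O)[C@H]2O[C@@]21C | target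

**Totals**
Total step count: 10. Longest linear sequence: 10 steps (1 and 2 to 18).

**Three steps most likely to fail**

Step 4 (angeloylation of a hindered epoxy alcohol; risk of slow acylation or isomerisation to the tiglate). The fallback sets out from 7 and comes back at 10. It builds the Z alkene by olefination instead of transferring it. Alcohol 7 is esterified with 2-[bis(2,2,2-trifluoroethoxy)phosphoryl]propanoic acid (DCC, catalytic DMAP, CH2Cl2) to give the phosphonopropanoate F1. A Still–Gennari olefination of F1 with acetaldehyde (KN(SiMe3)2, 18-crown-6, THF, −78 °C) then gives the Z ester 10.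

Step 5 (regioselectivity between the terminal and the internal trisubstituted alkene in the ene-chlorination). The fallback sets out from 10 and comes back at 16. SeO2 (catalytic)/t-BuOOH in CH2Cl2 oxidises the E-methyl of the terminal Me2C=CH unit, the usual terminal selectivity of farnesyl chains, to give the (E)-allylic alcohol F2. MsCl/Et3N followed by LiCl gives the primary allylic chloride F3. HF·pyridine gives the primary alcohol F4, and TEMPO/PhI(OAc)2 gives the epoxy aldehyde F5. F5 is a regioisomer of 13 that ionises to the same allylpalladium chloride 14, so it closes to 16 under the step 8 conditions.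

Step 8 (macrocyclisation yield and the C6 outcome; the stereochemical argument rests on chelation and on analogy with the 3-unsubstituted series). The fallback sets out from 13 and comes back at 18. If ring closure gives mainly the C6-epimeric alcohol F6, C6 is set by SN2 inversion instead of by the allylation. A Mitsunobu reaction with acetic acid (PPh3, DIAD, AcOH, toluene), a known way to invert carbinols next to epoxides, gives the inverted acetate F7 directly. Hydrogenation of F7 with RhCl(PPh3)3/H2 then gives 18, bypassing 17.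

**Further compounds**
F1 | step 4 | (2R,3R,4R,6E)-1-(tert-butyldimethylsilyloxy)-2,3-epoxy-3,7,11-trimethyldodeca-6,10-dien-4-yl 2-[bis(2,2,2-trifluoroethoxy)phosphoryl]propanoate (both epimers at the phosphonate carbon) | CC(C(=O)O[C@@H]([C@@]1(C)O[C@@H]1CO[Si](C)(C)C(C)(C)C)C/C=C(\C)CCC=C(C)C)P(=O)(OCC(F)(F)F)OCC(F)(F)F
F2 | step 5 | (2R,3R,4R,6E,10E)-1-(tert-butyldimethylsilyloxy)-2,3-epoxy-12-hydroxy-3,7,11-trimethyldodeca-6,10-dien-4-yl (Z)-2-methylbut-2-enoate | C/C=C(/C)C(=O)O[C@@H]([C@@]1(C)O[C@@H]1CO[Si](C)(C)C(C)(C)C)C/C=C(\C)CC/C=C(\C)CO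
F3 | step 5 | (2R,3R,4R,6E,10E)-1-(tert-butyldimethylsilyloxy)-12-chloro-2,3-epoxy-3,7,11-trimethyldodeca-6,10-dien-4-yl (Z)-2-methylbut-2-enoate | C/C=C(/C)C(=O)O[C@@H]([C@@]1(C)O[C@@H]1CO[Si](C)(C)C(C)(C)C)C/C=C(\C)CC/C=C(\C)CCl
F4 | step 5 | (2R,3R,4R,6E,10E)-12-chloro-2,3-epoxy-1-hydroxy-3,7,11-trimethyldodeca-6,10-dien-4-yl (Z)-2-methylbut-2-enoate | C/C=C(/C)C(=O)O[C@@H]([C@@]1(C)O[C@@H]1CO)C/C=C(\C)CC/C=C(\C)CCl
F5 | step 5 | (2S,3R,4R,6E,10E)-12-chloro-2,3-epoxy-3,7,11-trimethyl-1-oxododeca-6,10-dien-4-yl (Z)-2-methylbut-2-enoate | C/C=C(/C)C(=O)O[C@@H]([C@@]1(C)O[C@@H]1C=O)C/C=C(\C)CC/C=C(\C)CCl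
F6 | step 8 | (1(10)E,3R,4R,5R,6R,7R)-4,5-epoxy-6-hydroxygermacra-1(10),11-dien-3-yl (Z)-2-methylbut-2-enoate (C6 epimer of 16) | C/C=C(/C)C(=O)O[C@@H]1C/C=C(\C)CC[C@H](C(C)=C)[C@@H](O)[C@H]2O[C@@]21C
F7 | step 8 | (1(10)E,3R,4R,5R,6S,7R)-6-acetoxy-4,5-epoxygermacra-1(10),11-dien-3-yl (Z)-2-methylbut-2-enoate | C/C=C(/C)C(=O)O[C@@H]1C/C=C(\C)CC[C@H](C(C)=C)[C@H](OC(C)=O)[C@H]2O[C@@]21C
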